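## The problem

Compound 14 is a flavonol: benzo ring A is fused to pyranone ring C (O1, C2, C3, C4, C4a, C8a), and ring B sits on C2. There is no stereocentre. The task is to tell seven oxygens apart: five end up free (C3, C5, C8, C3', C5') and two methylated (C7, C4'). The hydroxyls at C5 and C8 are para to each other, so ring A is a hydroquinone that air oxidises to the chromene-5,8-dione in base. The 5,7,8-pattern can also isomerise to 5,6,7 through ring opening in hot strong acid, and ring B is an oxidisable pyrogallol monoether. The free phenols therefore have to be released last, without base and without oxidant. Ring C is made most cheaply by oxidative cyclisation of a 2'-hydroxychalcone, which also installs the C3 hydroxyl. That reaction is reliable only when the chalcone has no substituent at 6', the future C5. The feature that resolves this is that C5–H of ring A lies peri to the C4 carbonyl oxygen of ring C. A metal bound to that oxygen reaches C5 through a five-membered ring (metal, O, C4, C4a, C5) and reaches no other C–H bond. The C5 oxygen can thus be added last to a flavonol whose ring A comes from a 2,3,4-trioxygenated acetophenone.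

## Retrosynthesis

**14 from 13.** The four ester C–O bonds at C3, C8, C3' and C5' are cut, giving tetraacetate 13. Acid-catalysed methanolysis is preferred to base because the 5,8-hydroquinone is never a phenoxide in air. The forward step must only leave the two methyl ethers and the flavonol core alone.

**13 from 11 (key disconnection).** The C5–O bond is cut, giving 11, which has hydrogen at C5. The neighbouring choice, carrying the C5 oxygen from the start, would need a 3,6-dioxygenated 2-hydroxyacetophenone with differentiated oxygens and would place a 6' substituent on the chalcone. Cutting C5–O instead lets ring A come from the purchasable ketone 5. The forward reaction is the carbonyl-directed ruthenium-catalysed C–H oxygenation with PhI(OCOCF3)2 in CF3CO2H/(CF3CO)2O. It delivers the C5 trifluoroacetate 12, which is hydrolysed on work-up. The medium is hot, strongly acidic and oxidising. Benzyl ethers would ionise in it and their electron-rich rings would be attacked by the trivalent iodine reagent. The four spectator hydroxyls are therefore carried as acetates, which are acid-stable and electron-withdrawing. Hydroxylating the free tetraol 10 directly, with the anhydride acylating it in the flask, would be two steps shorter. It was not chosen because the free 3-hydroxy-4-keto unit is a strong chelator for ruthenium.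

**11 from 10 from 9.** The four acetates are cut back to tetraol 10, and the three benzyl ethers of 9 are restored. Benzyl ethers are needed earlier because the chalcone condensation and the alkaline peroxide step require base-stable protection. The exchange costs one step more than a perbenzylated substrate would, and buys a substrate that fits the known tolerance of the oxidation.

**9 from 7.** The O1–C2 bond and the C3–O bond are cut, opening ring C to chalcone 7. The forward step is the Algar–Flynn–Oyamada reaction, which passes through dihydroflavonol 8. It forms the ring and the C3 hydroxyl in one operation, which a flavone synthesis followed by C3 oxidation would need two steps for. It requires a free 6' position, which 7 has.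

**7 from 6 and 4.** The Cα–Cβ bond of the enone is cut, giving ketone 6 and aldehyde 4. The forward step is a Claisen–Schmidt condensation with a non-enolisable aldehyde. The two fragments carry all the oxygens of rings A and B except the one at C5.

**6 from 5; 4 from 3, 2 and 1.** Ketone 6 is the 3-O-benzyl ether of purchasable 5, whose 2-hydroxyl is chelated and stays free. Aldehyde 4 comes from acid 1 by exhaustive benzylation to ester 2, reduction to alcohol 3 and oxidation.

## Roads not taken

**Alternative 1:** Ring C is cut at C4a–C4, C4–C3 and O1–C2, giving iodophenol A2, carbon monoxide and arylacetylene A3. In the forward step PdCl2(PPh3)2 and a secondary amine generate zerovalent palladium. This inserts into the C–I bond, takes up CO and couples with A3 to give an alkynone. The phenol oxygen then adds to the alkyne in a 6-endo closure to give flavone A1.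
- Merits: the route is convergent, all ring A oxygens are fixed by construction, and no late C–H oxidation at C5 is needed.
- Weak points: A1 has no oxygen at C3, so a separate C3 hydroxylation of a penta-alkoxyflavone replaces the C5 oxidation that was avoided. A2 is a fully substituted benzene with four differentiated oxygens and an iodine, and would need several regioselective steps. Its iodide is flanked by two oxygens, which slows CO insertion, so direct alkyne coupling to a benzofuran and 5-exo closure to an aurone compete.
- Comparison: this road is better on regiochemical certainty at C5. The chosen plan sets against it a ring A that is bought and a C3 hydroxyl that arrives with the ring closure.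

**Alternative 2:** The C2–C3 bond is cut, and behind it O1–C2. Ketone A6 is acylated on its phenol with the ring B acid to give ester A5. LiN(SiMe3)2 or KOtBu enolises the benzyloxyacetyl group, and the enolate carbon attacks the neighbouring aryl ester carbonyl to give diketone A4 (Baker–Venkataraman shift). Acid then closes ring C to the pentabenzyl flavonol A7, and hydrogenolysis gives 14.
- Merits: every oxygen is in place from the start, all steps are classical, and the final unmasking is a neutral hydrogenolysis. This is a gentler end than ester solvolysis and involves no transition-metal C–H step.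
- Weak points: A6 is a pentasubstituted benzene with four differently protected oxygens. Making it from purchasable phenols takes a nuclear oxidation, selective protections and an acylation between two oxygens. The ester A5 is built on a hindered, chelated phenol.
- Comparison: this road is more reliable in its key step and its last step. The chosen plan sets against it a much shorter access to ring A and a ten-step total. If the C–H oxygenation fails for good, this is the strongest replacement.

**Alternative 3:** Ring A is cut at C4a–C5 and earlier at C8–C8a. Pyranone A10 is metalated at C6 and added to the semisquarate A11 to give cyclobutenone A9. Heating opens the four-membered ring to a dienylketene (Moore ring expansion). The ketene carbon bonds to C5 of the pyranone in a six-electron electrocyclisation, and tautomerisation gives hydroquinone A8, one hydrogenolysis from 14.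
- Merits: both hydroquinone oxygens and the C7 methoxyl are placed by construction, with no differentiation of ring A oxygens at all.
- Weak points: A10 has no simple source. Its C6 metalation competes with addition to its own carbonyl, and closure of a ketene onto a pyranone double bond has thin precedent compared with arenes and alkenes. A8 is formed hot as a free hydroquinone and may oxidise.
- Comparison: this road equals the chosen plan in the economy of the last steps and is better on regiochemistry. The chosen plan sets against it purchasable building blocks, a classical flavonol assembly and a key step with direct precedent on flavones.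

Key step: step 9

Assumption: 1-(2,3-dihydroxy-4-methoxyphenyl)ethanone 5 is taken as a purchasable compound, which saves the borate-mediated 4-O-methylation of 2,3,4-trihydroxyacetophenone.

## Route

Step 1
Reactants: 1 3,5-dihydroxy-4-methoxybenzoic acid
Product: 2 benzyl 3,5-bis(benzyloxy)-4-methoxybenzoate
Conditions: BnBr (3.5 equiv), K2CO3, DMF, 60 °C
Reagents that add atoms: benzyl bromide, BrCc1ccccc1
Why: Williamson alkylation of both phenols and of the carboxylate in one operation; the benzyl ester is removed in the next step.

Step 2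
Reactants: 2 benzyl 3,5-bis(benzyloxy)-4-methoxybenzoate
Product: 3 [3,5-bis(benzyloxy)-4-methoxyphenyl]methanol
Conditions: LiAlH4, THF, 0 °C to rt
Reagents that add atoms: none
Why: Hydride reduction of a benzoate ester to the benzylic alcohol; aryl benzyl and methyl ethers are inert to LiAlH4.

Step 3
Reactants: 3 [3,5-bis(benzyloxy)-4-methoxyphenyl]methanol
Product: 4 3,5-bis(benzyloxy)-4-methoxybenzaldehyde
Conditions: MnO2, CH2Cl2, rt
Reagents that add atoms: none
Why: MnO2 oxidation of a benzylic alcohol stops at the aldehyde and leaves the ethers untouched.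

Step 4
Reactants: 5 1-(2,3-dihydroxy-4-methoxyphenyl)ethanone
Product: 6 1-[3-(benzyloxy)-2-hydroxy-4-methoxyphenyl]ethanone
Conditions: BnBr (1.05 equiv), K2CO3 (1.1 equiv), acetone, reflux
Reagents that add atoms: benzyl bromide, BrCc1ccccc1
Why: Williamson etherification; the 2-hydroxyl is hydrogen-bonded to the acetyl carbonyl and is the poorer nucleophile, the same selectivity that lets 2,3,4-trihydroxyacetophenone be dialkylated at O3 and O4 only.

Step 5
Reactants: 6 1-[3-(benzyloxy)-2-hydroxy-4-methoxyphenyl]ethanone; 4 3,5-bis(benzyloxy)-4-methoxybenzaldehyde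
Product: 7 (E)-1-[3-(benzyloxy)-2-hydroxy-4-methoxyphenyl]-3-[3,5-bis(benzyloxy)-4-methoxyphenyl]prop-2-en-1-one
Conditions: KOH (50% aq.), EtOH/THF, rt
Reagents that add atoms: none
Why: Claisen–Schmidt condensation of a methyl ketone with a non-enolisable aldehyde; dehydration of the aldol gives the conjugated E enone under thermodynamic control.

Step 6
Reactants: 7 (E)-1-[3-(benzyloxy)-2-hydroxy-4-methoxyphenyl]-3-[3,5-bis(benzyloxy)-4-methoxyphenyl]prop-2-en-1-one
Product: 9 8-(benzyloxy)-2-[3,5-bis(benzyloxy)-4-methoxyphenyl]-3-hydroxy-7-methoxychromen-4-one, via trans-dihydroflavonol 8 (not isolated)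
Conditions: 30% H2O2, 2 M NaOH, MeOH/THF, 0 °C to rt; then HCl to pH 3
Reagents that add atoms: hydrogen peroxide, OO
Why: Algar–Flynn–Oyamada reaction; the phenoxide closes onto Cβ while hydroperoxide delivers oxygen to Cα to give 8, which more alkaline peroxide dehydrogenates to the flavonol; with no 6' substituent the six-membered closure is favoured over aurone formation, and the two stereocentres of 8 are not controlled because they vanish.

Step 7
Reactants: 9 8-(benzyloxy)-2-[3,5-bis(benzyloxy)-4-methoxyphenyl]-3-hydroxy-7-methoxychromen-4-one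
Product: 10 2-(3,5-dihydroxy-4-methoxyphenyl)-3,8-dihydroxy-7-methoxychromen-4-one
Conditions: H2 (1 atm), 10% Pd/C, THF/MeOH, rt
Reagents that add atoms: none
Why: Hydrogenolysis of three aryl benzyl ethers; the tetrasubstituted C2=C3 bond and the vinylogous ester carbonyl of the flavonol are reduced far more slowly at one atmosphere.

Step 8
Reactants: 10 2-(3,5-dihydroxy-4-methoxyphenyl)-3,8-dihydroxy-7-methoxychromen-4-one
Product: 11 3,8-bis(acetyloxy)-2-[3,5-bis(acetyloxy)-4-methoxyphenyl]-7-methoxychromen-4-one
Conditions: Ac2O, pyridine, DMAP (cat.), rt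
Reagents that add atoms: acetic anhydride, CC(=O)OC(C)=O
Why: DMAP-catalysed peracetylation of three phenols and the enolic C3 hydroxyl; it converts the electron-rich phenols into acid-stable, electron-poor esters for step 9.

Step 9
Reactants: 11 3,8-bis(acetyloxy)-2-[3,5-bis(acetyloxy)-4-methoxyphenyl]-7-methoxychromen-4-one
Product: 13 3,8-bis(acetyloxy)-2-[3,5-bis(acetyloxy)-4-methoxyphenyl]-5-hydroxy-7-methoxychromen-4-one, via C5 trifluoroacetate 12 (not isolated)
Conditions: [RuCl2(p-cymene)]2 (5 mol %), PhI(OCOCF3)2 (2 equiv), CF3CO2H/(CF3CO)2O, 80 °C; then THF/pH 7 phosphate buffer, rt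
Reagents that add atoms: [bis(trifluoroacetoxy)iodo]benzene, O=C(O[I](OC(=O)C(F)(F)F)c1ccccc1)C(F)(F)F
Why: This is the known ketone-directed, ruthenium-catalysed ortho C–H hydroxylation of aryl ketones, which has been shown at C5 of chromones and flavones. In CF3CO2H the chlorides of [RuCl2(p-cymene)]2 are exchanged for trifluoroacetate, the C4 carbonyl oxygen of 11 binds the divalent ruthenium, and carboxylate-assisted concerted metalation–deprotonation at C5 gives a five-membered ruthenacycle (Ru, O, C4, C4a, C5). PhI(OCOCF3)2 oxidises this to tetravalent ruthenium, and C–O reductive elimination gives trifluoroacetate 12 and returns the catalyst. The anhydride keeps the new oxygen acylated, so the product neither chelates the catalyst through a 5-hydroxy-4-keto unit nor is oxidised on to the quinone; the buffered work-up then hydrolyses the labile aryl trifluoroacetate while the four acetates stay. No ring is closed and no stereocentre is formed. The step needs C5 over C6 and over C2'/C6' of ring B: only C5 can reach a five-membered metallacycle from the carbonyl oxygen, C6 could react only by undirected electrophilic attack, and ring B would need a seven-membered chelate. The acetates secure the rest: they survive CF3CO2H/(CF3CO)2O where benzyl ethers would ionise, and they make rings A and B too electron-poor for direct oxidation by the trivalent iodine reagent.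

Step 10
Reactants: 13 3,8-bis(acetyloxy)-2-[3,5-bis(acetyloxy)-4-methoxyphenyl]-5-hydroxy-7-methoxychromen-4-one
Product: 14 2-(3,5-dihydroxy-4-methoxyphenyl)-3,5,8-trihydroxy-7-methoxychromen-4-one
Conditions: HCl (1.25 M in MeOH), degassed, 50 °C, Ar
Reagents that add atoms: none
Why: Acid-catalysed transesterification of the three aryl acetates and the enol acetate to methyl acetate; the acidic, oxygen-free medium keeps the 5,8-hydroquinone protonated and away from phenoxide autoxidation, and the methyl ethers are inert.

## Compound list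

1 | 3,5-dihydroxy-4-methoxybenzoic acid | COc1c(O)cc(C(=O)O)cc1O | starting material
2 | benzyl 3,5-bis(benzyloxy)-4-methoxybenzoate | COc1c(OCc2ccccc2)cc(C(=O)OCc2ccccc2)cc1OCc1ccccc1 | intermediate
3 | [3,5-bis(benzyloxy)-4-methoxyphenyl]methanol | COc1c(OCc2ccccc2)cc(CO)cc1OCc1ccccc1 | intermediate
4 | 3,5-bis(benzyloxy)-4-methoxybenzaldehyde | COc1c(OCc2ccccc2)cc(C=O)cc1OCc1ccccc1 | intermediate
5 | 1-(2,3-dihydroxy-4-methoxyphenyl)ethanone | CC(=O)c1ccc(OC)c(O)c1O | starting material
6 | 1-[3-(benzyloxy)-2-hydroxy-4-methoxyphenyl]ethanone | CC(=O)c1ccc(OC)c(OCc2ccccc2)c1O | intermediate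
7 | (E)-1-[3-(benzyloxy)-2-hydroxy-4-methoxyphenyl]-3-[3,5-bis(benzyloxy)-4-methoxyphenyl]prop-2-en-1-one | COc1ccc(C(=O)/C=C/c2cc(OCc3ccccc3)c(OC)c(OCc3ccccc3)c2)c(O)c1OCc1ccccc1 | intermediate
8 | rac-(2R,3R)-8-(benzyloxy)-2-[3,5-bis(benzyloxy)-4-methoxyphenyl]-3-hydroxy-7-methoxy-2,3-dihydrochromen-4-one (trans; racemate, one enantiomer drawn; formed in the flask) | COc1ccc2C(=O)[C@H](O)[C@@H](c3cc(OCc4ccccc4)c(OC)c(OCc4ccccc4)c3)Oc2c1OCc1ccccc1 | intermediate
9 | 8-(benzyloxy)-2-[3,5-bis(benzyloxy)-4-methoxyphenyl]-3-hydroxy-7-methoxychromen-4-one | COc1ccc2c(=O)c(O)c(-c3cc(OCc4ccccc4)c(OC)c(OCc4ccccc4)c3)oc2c1OCc1ccccc1 | intermediate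
10 | 2-(3,5-dihydroxy-4-methoxyphenyl)-3,8-dihydroxy-7-methoxychromen-4-one | COc1ccc2c(=O)c(O)c(-c3cc(O)c(OC)c(O)c3)oc2c1O | intermediate
11 | 3,8-bis(acetyloxy)-2-[3,5-bis(acetyloxy)-4-methoxyphenyl]-7-methoxychromen-4-one | COc1ccc2c(=O)c(OC(C)=O)c(-c3cc(OC(C)=O)c(OC)c(OC(C)=O)c3)oc2c1OC(C)=O | intermediate
12 | 3,8-bis(acetyloxy)-2-[3,5-bis(acetyloxy)-4-methoxyphenyl]-7-methoxy-4-oxochromen-5-yl trifluoroacetate (formed in the flask) | COc1cc(OC(=O)C(F)(F)F)c2c(=O)c(OC(C)=O)c(-c3cc(OC(C)=O)c(OC)c(OC(C)=O)c3)oc2c1OC(C)=O | intermediate
13 | 3,8-bis(acetyloxy)-2-[3,5-bis(acetyloxy)-4-methoxyphenyl]-5-hydroxy-7-methoxychromen-4-one | COc1cc(O)c2c(=O)c(OC(C)=O)c(-c3cc(OC(C)=O)c(OC)c(OC(C)=O)c3)oc2c1OC(C)=O | intermediate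
14 | 2-(3,5-dihydroxy-4-methoxyphenyl)-3,5,8-trihydroxy-7-methoxychromen-4-one | COc1cc(O)c2c(=O)c(O)c(-c3cc(O)c(OC)c(O)c3)oc2c1O | target

## Step count and risks

Total: 10 steps. Longest linear sequence: 9 steps (1 to 14 through steps 1, 2, 3, 5, 6, 7, 8, 9 and 10); the ring A branch is step 4 alone.

**Step 9 (key step).** The most likely failures are these:
- undirected oxidation of ring B or of C6 by the trivalent iodine reagent;
- acyl exchange or loss of acetates in the hot acid, after which a freed 3-hydroxy-4-keto unit would bind the ruthenium;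
- competing metalation at C2' directed by the neighbouring aryl acetate.

Partial acyl exchange alone is harmless, because the crude mixture converges in step 10. If the oxygenation itself fails, the C5 oxygen would be brought in by para-oxidation of an 8-phenol instead of by C–H metalation. This fallback sets out from 5 (with aldehyde 4) and rejoins the route at 14. Ketone 5 would be alkylated at O3 with MOMCl and iPr2NEt in CH2Cl2 to give 1-[2-hydroxy-4-methoxy-3-(methoxymethoxy)phenyl]ethanone F1. Condensation with 4 under the conditions of step 5 gives (E)-3-[3,5-bis(benzyloxy)-4-methoxyphenyl]-1-[2-hydroxy-4-methoxy-3-(methoxymethoxy)phenyl]prop-2-en-1-one F2. Alkaline peroxide as in step 6 gives, through the trans-dihydroflavonol F3, 2-[3,5-bis(benzyloxy)-4-methoxyphenyl]-3-hydroxy-7-methoxy-8-(methoxymethoxy)chromen-4-one F4. BnBr and K2CO3 in DMF then give 3-(benzyloxy)-2-[3,5-bis(benzyloxy)-4-methoxyphenyl]-7-methoxy-8-(methoxymethoxy)chromen-4-one F5. HCl in MeOH removes the acetal to give 3-(benzyloxy)-2-[3,5-bis(benzyloxy)-4-methoxyphenyl]-8-hydroxy-7-methoxychromen-4-one F6, the only free phenol of which has its para position (C5) open. Teuber oxidation with ON(SO3K)2 and KH2PO4 in aqueous acetone gives 3-(benzyloxy)-2-[3,5-bis(benzyloxy)-4-methoxyphenyl]-7-methoxychromene-4,5,8-trione F7. H2 over 10% Pd/C then reduces the quinone and cleaves the three benzyl ethers in one operation to give 14.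

**Step 6.** The flavonol may be degraded by excess alkaline peroxide, the lipophilic chalcone may react sluggishly in the aqueous medium, or five-membered closure to an aurone may intrude. The fallback separates ring closure from C3 oxygenation. It sets out from 7 and returns at 9. Catalytic I2 in DMSO at 120 °C would cyclise and dehydrogenate 7 to 8-(benzyloxy)-2-[3,5-bis(benzyloxy)-4-methoxyphenyl]-7-methoxychromen-4-one F8. Dimethyldioxirane in acetone/CH2Cl2 would epoxidise the C2=C3 bond to 8-(benzyloxy)-2-[3,5-bis(benzyloxy)-4-methoxyphenyl]-2,3-epoxy-7-methoxy-2,3-dihydrochromen-4-one F9 (racemic, necessarily cis-fused). Catalytic TsOH would then open and isomerise it to 9.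

**Step 4.** Alkylation may not stop cleanly at O3, giving some 2-O-benzyl and dibenzyl ether. The fallback uses chelation to remove a group instead of to spare one. It sets out from 5 and returns at 6. Excess BnBr and K2CO3 in DMF would give 1-[2,3-bis(benzyloxy)-4-methoxyphenyl]ethanone F10. MgBr2·OEt2 in toluene/Et2O at reflux would then cleave only the benzyl ether ortho to the carbonyl, through a six-membered magnesium chelate, to give 6.

**Step 10.** The liberated hydroquinone may be oxidised to the quinone during solvolysis or purification, and the last acetates may cleave slowly, leaving polar mixtures that are hard to separate. The fallback moves the purification to a robust ether and makes the final unmasking reductive. It sets out from 13 and returns at 14. K2CO3 and BnBr in degassed DMF/MeOH would exchange each acetate for a benzyl ether as it is cleaved, while the chelated C5 hydroxyl stays free, to give 3,8-bis(benzyloxy)-2-[3,5-bis(benzyloxy)-4-methoxyphenyl]-5-hydroxy-7-methoxychromen-4-one F11. Hydrogenolysis over 10% Pd/C would then give 14 with toluene as the only by-product.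

## Further compounds

F1 | step 9 | 1-[2-hydroxy-4-methoxy-3-(methoxymethoxy)phenyl]ethanone | COCOc1c(OC)ccc(C(C)=O)c1O
F2 | step 9 | (E)-3-[3,5-bis(benzyloxy)-4-methoxyphenyl]-1-[2-hydroxy-4-methoxy-3-(methoxymethoxy)phenyl]prop-2-en-1-one | COCOc1c(OC)ccc(C(=O)/C=C/c2cc(OCc3ccccc3)c(OC)c(OCc3ccccc3)c2)c1O
F3 | step 9 | rac-(2R,3R)-2-[3,5-bis(benzyloxy)-4-methoxyphenyl]-3-hydroxy-7-methoxy-8-(methoxymethoxy)-2,3-dihydrochromen-4-one (trans; racemate, one enantiomer drawn; formed in the flask) | COCOc1c(OC)ccc2C(=O)[C@H](O)[C@@H](c3cc(OCc4ccccc4)c(OC)c(OCc4ccccc4)c3)Oc12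
F4 | step 9 | 2-[3,5-bis(benzyloxy)-4-methoxyphenyl]-3-hydroxy-7-methoxy-8-(methoxymethoxy)chromen-4-one | COCOc1c(OC)ccc2c(=O)c(O)c(-c3cc(OCc4ccccc4)c(OC)c(OCc4ccccc4)c3)oc12
F5 | step 9 | 3-(benzyloxy)-2-[3,5-bis(benzyloxy)-4-methoxyphenyl]-7-methoxy-8-(methoxymethoxy)chromen-4-one | COCOc1c(OC)ccc2c(=O)c(OCc3ccccc3)c(-c3cc(OCc4ccccc4)c(OC)c(OCc4ccccc4)c3)oc12
F6 | step 9 | 3-(benzyloxy)-2-[3,5-bis(benzyloxy)-4-methoxyphenyl]-8-hydroxy-7-methoxychromen-4-one | COc1ccc2c(=O)c(OCc3ccccc3)c(-c3cc(OCc4ccccc4)c(OC)c(OCc4ccccc4)c3)oc2c1O
F7 | step 9 | 3-(benzyloxy)-2-[3,5-bis(benzyloxy)-4-methoxyphenyl]-7-methoxychromene-4,5,8-trione | COC1=CC(=O)c2c(oc(-c3cc(OCc4ccccc4)c(OC)c(OCc4ccccc4)c3)c(OCc3ccccc3)c2=O)C1=O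
F8 | step 6 | 8-(benzyloxy)-2-[3,5-bis(benzyloxy)-4-methoxyphenyl]-7-methoxychromen-4-one | COc1ccc2c(=O)cc(-c3cc(OCc4ccccc4)c(OC)c(OCc4ccccc4)c3)oc2c1OCc1ccccc1
F9 | step 6 | 8-(benzyloxy)-2-[3,5-bis(benzyloxy)-4-methoxyphenyl]-2,3-epoxy-7-methoxy-2,3-dihydrochromen-4-one (racemic, cis-fused oxirane; one enantiomer drawn) | COc1ccc2C(=O)[C@@H]3O[C@]3(c3cc(OCc4ccccc4)c(OC)c(OCc4ccccc4)c3)Oc2c1OCc1ccccc1
F10 | step 4 | 1-[2,3-bis(benzyloxy)-4-methoxyphenyl]ethanone | CC(=O)c1ccc(OC)c(OCc2ccccc2)c1OCc1ccccc1
F11 | step 10 | 3,8-bis(benzyloxy)-2-[3,5-bis(benzyloxy)-4-methoxyphenyl]-5-hydroxy-7-methoxychromen-4-one | COc1cc(O)c2c(=O)c(OCc3ccccc3)c(-c3cc(OCc4ccccc4)c(OC)c(OCc4ccccc4)c3)oc2c1OCc1ccccc1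
A1 | alternative 1 | 5,8-bis(benzyloxy)-2-[3,5-bis(benzyloxy)-4-methoxyphenyl]-7-methoxychromen-4-one | COc1cc(OCc2ccccc2)c2c(=O)cc(-c3cc(OCc4ccccc4)c(OC)c(OCc4ccccc4)c3)oc2c1OCc1ccccc1
A2 | alternative 1 | 3,6-bis(benzyloxy)-2-iodo-5-methoxyphenol | COc1cc(OCc2ccccc2)c(I)c(O)c1OCc1ccccc1
A3 | alternative 1 | 1,3-bis(benzyloxy)-5-ethynyl-2-methoxybenzene | COc1c(OCc2ccccc2)cc(C#C)cc1OCc1ccccc1
A4 | alternative 2 | 2-(benzyloxy)-1-[3,6-bis(benzyloxy)-2-hydroxy-4-methoxyphenyl]-3-[3,5-bis(benzyloxy)-4-methoxyphenyl]propane-1,3-dione (racemic, configurationally labile) | COc1cc(OCc2ccccc2)c(C(=O)C(OCc2ccccc2)C(=O)c2cc(OCc3ccccc3)c(OC)c(OCc3ccccc3)c2)c(O)c1OCc1ccccc1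
A5 | alternative 2 | 3,6-bis(benzyloxy)-2-[(benzyloxy)acetyl]-5-methoxyphenyl 3,5-bis(benzyloxy)-4-methoxybenzoate | COc1cc(OCc2ccccc2)c(C(=O)COCc2ccccc2)c(OC(=O)c2cc(OCc3ccccc3)c(OC)c(OCc3ccccc3)c2)c1OCc1ccccc1
A6 | alternative 2 | 2-(benzyloxy)-1-[3,6-bis(benzyloxy)-2-hydroxy-4-methoxyphenyl]ethanone | COc1cc(OCc2ccccc2)c(C(=O)COCc2ccccc2)c(O)c1OCc1ccccc1
A7 | alternative 2 | 3,5,8-tris(benzyloxy)-2-[3,5-bis(benzyloxy)-4-methoxyphenyl]-7-methoxychromen-4-one | COc1cc(OCc2ccccc2)c2c(=O)c(OCc3ccccc3)c(-c3cc(OCc4ccccc4)c(OC)c(OCc4ccccc4)c3)oc2c1OCc1ccccc1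
A8 | alternative 3 | 3-(benzyloxy)-2-[3,5-bis(benzyloxy)-4-methoxyphenyl]-5,8-dihydroxy-7-methoxychromen-4-one | COc1cc(O)c2c(=O)c(OCc3ccccc3)c(-c3cc(OCc4ccccc4)c(OC)c(OCc4ccccc4)c3)oc2c1O
A9 | alternative 3 | 3-(benzyloxy)-2-[3,5-bis(benzyloxy)-4-methoxyphenyl]-6-(1-hydroxy-2-methoxy-4-oxocyclobut-2-en-1-yl)pyran-4-one (racemic) | COC1=CC(=O)C1(O)c1cc(=O)c(OCc2ccccc2)c(-c2cc(OCc3ccccc3)c(OC)c(OCc3ccccc3)c2)o1
A10 | alternative 3 | 3-(benzyloxy)-2-[3,5-bis(benzyloxy)-4-methoxyphenyl]pyran-4-one | O=c1ccoc(-c2cc(OCc3ccccc3)c(OC)c(OCc3ccccc3)c2)c1OCc1ccccc1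
A11 | alternative 3 | 3-methoxycyclobut-3-ene-1,2-dione | COC1=CC(=O)C1=O
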